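**What's asked.** 3 numbers are wanted for this flask. The last lies beyond Friday's final reading at 8.00 min, so it gets the bracket.

- Friday's: starting material 30 mM; partner 120 mM; catalyst 0.75 mM; added ligand 0.70 mM; run made earlier
- flask: starting material 30 mM; partner 60.0 mM; catalyst 0.75 mM; added ligand 0.70 mM; time 40 min

Friday's run (percent of the starting material charged)

| time / min | target / % |
|---|---|
| 0.417 | 24.0 |
| 1.33 | 50.9 |
| 2.50 | 64.0 |
| 3.00 | 68.0 |
| 5.00 | 71.6 |
| 6.00 | 70.8 |
| 8.00 | 71.0 |

(readings scatter by 0.5 percentage points)

1. amount of target in percent of the starting material charged, at 2.0 min, 10 min and 40 min

- candidate steps: catalyst + added ligand <-> idle complex; starting material + partner <-> target; target + catalyst <-> isomer of the product + catalyst; starting material + partner <-> isomer of the product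

**Upper bound.** Friday's target averages 71.1% over its last 3 readings. If that plateau is a fixed share between parallel routes, half the partner leaves it unchanged, and this figure is the ceiling here.

**Lower bound.** Suppose instead that the plateau is the equilibrium of starting material and partner with target, and read everything missing as starting material. Friday then gives K = [target]/([starting material][partner]) = 0.0250 mM⁻¹. On this flask's charge, K gives a plateau of 52.5%.

**The correction.** The candidate steps also let catalyst turn target into its isomer, a leak on top of either plateau. Call the drain d, the fraction of the target lost per minute on the plateau. Friday's readings from 5.00 min to 8.00 min give 0.00281 min⁻¹, and two standard deviations of that slope allow up to 0.00944 min⁻¹. Counting the leak from 10 min to 40 min, that upper d lowers the floor to 39.6%. The candidate list writes the target step as reversible, so I take the equilibrium plateau and the read d, and I commit to 48.3% at 40 min.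

**The forecast.** It gives 40%, 60% and 58%, saying “Later values are a hedge between the two pictures”. Its last value is higher than mine. That value is also higher than my floor. It is lower than my ceiling, so it lies inside the bracket.

**The result.** The flask gives 38.6%, 54.3% and 44.9%, so the forecast's last value stands 13 percentage points too high.

    catalyst + added ligand ⇌ idle complex (K = 960 M⁻¹, k = 87.0 M⁻¹ min⁻¹)
    starting material + partner ⇌ target (K = 34.0 M⁻¹, k = 5.80 M⁻¹ min⁻¹)
    target + catalyst ⇌ isomer of the product + catalyst, rate k3*[catalyst]*[target] forward; the back reaction follows from the equilibrium constant (k = 12.0 M⁻¹ min⁻¹)
    starting material + partner ⇌ isomer of the product (K = 290 M⁻¹, k = 0.150 M⁻¹ min⁻¹)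

Between 10.0 min and 40.0 min this flask's isomer of the product rises from 6.81% to 22.1%. Over that stretch its target shrinks by a fraction 0.00634 min⁻¹, more than Friday's read d of 0.00281 min⁻¹ and less than the allowed 0.00944 min⁻¹.

Readings and results stem from a simulated flask from invented constants; the scatter is artificial.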